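**Plan**

Labdane locants are used as position labels only (C19 = carboxyl carbon on C4, C20 on C10, C17 on C8, C11–C16 = chain on C9); configuration is always that of the target, (4R,5S,9R,10S,13R).
Cuts, last to first: C15–O acetate; C8=C17 (methylenation of a C8 ketone); C11=C12 (Wittig, then hydrogenation); C10–C20 and C9–C11 together (enone–acetylene [2+2], then ozonolysis of the cyclobutene).
Enabling feature: C20 on C10 and C11 on C9 are vicinal, cis, and next to C8, so C10 and C9 are the β- and α-carbons of a ring B 9(10)-en-8-one.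
Forward order: ring A comes with the tetralone, its anisole ring becomes ring B by Birch reduction, the cyclobutene closes in the photocycloaddition and is opened by ozone, and the C12–C16 piece is joined by Wittig reaction.
Stereochemistry: C4 by resolution of the tetralin acid; C5 by equilibration and separation of the enone epimers; C10 (anti to H5) and C9 (cis to C10) in the photocycloaddition; C13 from (S)-2-methylbutane-1,4-diol.

Key step: step 8

Assumption: the 1-phenylethylamine enantiomer is taken to be the one that gives the less soluble salt with the (R)-acid.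

**Step 1**
Reactants: 1 6-methoxy-1-tetralone
Product: 2 rac-6-methoxy-1,2,3,4-tetrahydronaphthalene-1-carbonitrile
Conditions: TosMIC, KOt-Bu, DME/EtOH, 0 °C → 40 °C
Reagents that add atoms: p-toluenesulfonylmethyl isocyanide (TosMIC), Cc1ccc(cc1)S(=O)(=O)C[N+]#[C-]
Why: Van Leusen reductive cyanation turns the aryl ketone directly into the one-carbon-extended nitrile, the isocyanide carbon leaving as ethyl formate and the sulfonyl group as sulfinate.

**Step 2**
Reactants: 2 rac-6-methoxy-1,2,3,4-tetrahydronaphthalene-1-carbonitrile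
Product: 3 rac-6-methoxy-1-methyl-1,2,3,4-tetrahydronaphthalene-1-carbonitrile
Conditions: LiN(i-Pr)2, THF, −78 °C; MeI, −78 °C → rt
Reagents that add atoms: methyl iodide, CI
Why: Nitrile α-alkylation of the benzylic carbanion, which has a single acidic C–H, so the quaternary centre forms without over-alkylation (racemic).

**Step 3**
Reactants: 3 rac-6-methoxy-1-methyl-1,2,3,4-tetrahydronaphthalene-1-carbonitrile
Product: 4 rac-6-methoxy-1-methyl-1,2,3,4-tetrahydronaphthalene-1-carboxylic acid
Conditions: KOH, ethylene glycol, 190 °C; then aq. HCl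
Reagents that add atoms: potassium hydroxide, [K+].[OH-]; water, O
Why: Forcing alkaline nitrile hydrolysis (through the amide) is the standard access to hindered tertiary aryl acids, and the aryl methyl ether should tolerate it.

**Step 4**
Reactants: 4 rac-6-methoxy-1-methyl-1,2,3,4-tetrahydronaphthalene-1-carboxylic acid
Product: 5 1-phenylethylammonium (R)-6-methoxy-1-methyl-1,2,3,4-tetrahydronaphthalene-1-carboxylate
Conditions: 1-phenylethylamine (0.5 equiv, its enantiomer chosen to crystallise with the (R)-acid), EtOH/EtOAc, recrystallised to constant rotation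
Reagents that add atoms: 1-phenylethylamine, CC(N)c1ccccc1
Why: Classical resolution by diastereomeric salt crystallisation fixes C4, the one stereocentre that the substrate cannot control later.

**Step 5**
Reactants: 5 1-phenylethylammonium (R)-6-methoxy-1-methyl-1,2,3,4-tetrahydronaphthalene-1-carboxylate
Product: 6 (R)-6-methoxy-1-methyl-1,2,3,4-tetrahydronaphthalene-1-carboxylic acid
Conditions: 1 M HCl, EtOAc, rt
Reagents that add atoms: none
Why: Acid–base partition frees the acid from its ammonium salt without touching the quaternary stereocentre.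

**Step 6**
Reactants: 6 (R)-6-methoxy-1-methyl-1,2,3,4-tetrahydronaphthalene-1-carboxylic acid
Product: 9 (1R)-1-methyl-6-oxo-1,2,3,4,6,7,8,8a-octahydronaphthalene-1-carboxylic acid as a mixture of 8a-epimers, via dihydroanisole acid 7 (not isolated), via β,γ-unsaturated keto acid 8 (not isolated)
Conditions: Li, NH3(l)/THF/t-BuOH, −78 → −33 °C; NH4Cl; then 2 M HCl, THF, 50 °C
Reagents that add atoms: water, O
Why: Birch reduction of the anisole ring (the carboxylate is insulated by the quaternary carbon) gives the 2,5-dihydroanisole, acid hydrolyses its enol ether and moves the β,γ-double bond into conjugation, and C5 (C8a) is created as two epimers that interconvert through the dienol.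

**Step 7**
Reactants: 9 enone acid (8a-epimer mixture)
Product: 11 tert-butyl (1R,8aS)-1-methyl-6-oxo-1,2,3,4,6,7,8,8a-octahydronaphthalene-1-carboxylate (8a-H trans to the ester group), via tert-butyl ester epimer mixture 10 (not isolated)
Conditions: isobutylene, H2SO4 (cat.), CH2Cl2, sealed vessel, rt; aq. NaHCO3; crude ester: DBU (0.2 equiv), toluene, 80 °C; chromatography on silica, the recovered (8aR)-epimer going back into the DBU equilibration
Reagents that add atoms: isobutylene, CC(C)=C
Why: Acid-catalysed isobutylene esterification alkylates the hindered acid at oxygen and is indifferent to the neopentyl carbonyl, so both epimeric esters form; DBU then equilibrates C8a of the crude mixture through the extended dienolate, the (8aS)-ester is taken by chromatography, and the (8aR)-ester is recycled through the same equilibration.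

**Step 8**
Reactants: 11 enone tert-butyl ester; 12 acetylene
Product: 13 cyclobutene photoadduct: the 8-oxo tert-butyl ester in which C10 and C9 carry a cis-fused C20H=C11H bridge on the face opposite H5 (the face of the C4 ester)
Conditions: hν (medium-pressure Hg lamp, uranium-glass filter, λ > 340 nm), acetylene-saturated CH2Cl2, −78 °C, stopped short of full conversion
Reagents that add atoms: none
Why: Excitation of the enone and intersystem crossing give the twisted triplet, which bonds to acetylene at C10 to form a 1,4-biradical (α-keto radical at C9, vinyl radical at C11) that closes the C9–C11 bond after spin inversion; the closest known reactions are the enone–alkyne [2+2] photocycloaddition (cyclohexenone plus acetylene) and the angular functionalisation of octalones by allene photoaddition. The four-membered ring thus closes stepwise by biradical recombination and must be cis-fused to ring B, because a trans-fused bicyclo[4.2.0]octene is too strained. C10 is set by the pyramidal β-carbon of the relaxed triplet, which prefers the trans-decalin-like chair and bonds axially on the face opposite H5; C9 is set by the cis ring fusion, which places C11 cis to C20. The step needs face selectivity at C10, secured by H5 and the ring A chair, and selective excitation of the conjugated enone over the β,γ-unsaturated ketone product, secured by the long-wavelength filter and partial conversion. Regiochemistry does not arise because acetylene is symmetrical.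

**Step 9**
Reactants: 13 cyclobutene photoadduct
Product: 14 8,8-ethylenedioxy ketal of 13
Conditions: 1,2-bis(trimethylsilyloxy)ethane, TMSOTf (cat.), CH2Cl2, −78 → −40 °C; pyridine quench
Reagents that add atoms: 1,2-bis(trimethylsilyloxy)ethane, C[Si](C)(C)OCCO[Si](C)(C)C
Why: Noyori ketalisation masks C8 under aprotic low-temperature conditions, avoiding the acid-catalysed acyl shift of cyclobutene β,γ-unsaturated ketones and loss of the tert-butyl ester.

**Step 10**
Reactants: 15 (S)-2-methylbutane-1,4-diol
Product: 16 (S)-4-(tert-butyldimethylsilyloxy)-2-methylbutan-1-ol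
Conditions: TBSCl (1.0 equiv), imidazole, CH2Cl2, −40 → 0 °C; chromatography
Reagents that add atoms: tert-butyldimethylsilyl chloride, CC(C)(C)[Si](C)(C)Cl
Why: Sterically controlled monosilylation favours the unbranched C4 hydroxyl over the β-branched C1 hydroxyl, and the minor regioisomer and bis-silyl ether are removed by chromatography.

**Step 11**
Reactants: 16 (S)-4-(tert-butyldimethylsilyloxy)-2-methylbutan-1-ol
Product: 17 (S)-tert-butyl(4-iodo-3-methylbutoxy)dimethylsilane
Conditions: I2, PPh3, imidazole, CH2Cl2, 0 °C → rt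
Reagents that add atoms: iodine, II
Why: Appel-type iodination displaces the activated primary hydroxyl at a CH2 group, so the neighbouring stereocentre and the silyl ether are untouched.

**Step 12**
Reactants: 17 (S)-tert-butyl(4-iodo-3-methylbutoxy)dimethylsilane
Product: 18 [(S)-4-(tert-butyldimethylsilyloxy)-2-methylbutyl]triphenylphosphonium iodide
Conditions: PPh3, MeCN, K2CO3 (trace), reflux
Reagents that add atoms: triphenylphosphine, c1ccc(cc1)P(c1ccccc1)c1ccccc1
Why: SN2 quaternisation of PPh3 by the primary iodide (slow at the β-branched carbon, hence heat) gives the Wittig salt.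

**Step 13**
Reactants: 14 ketal cyclobutene
Product: 20 ketal dialdehyde (formyl C11 on C9, equatorial; formyl C20 on C10, axial; cis), via ozonide 19 (not isolated)
Conditions: O3, CH2Cl2, −78 °C; Me2S, −78 °C → rt; used crude
Reagents that add atoms: ozone, [O-][O+]=O
Why: Ozonolysis with reductive work-up cleaves the strained cyclobutene, the only C=C present, to the 1,4-dialdehyde; the cis relation of C11 and C20 is kept and is also the thermodynamic arrangement at C9.

**Step 14**
Reactants: 20 ketal dialdehyde; 18 phosphonium iodide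
Product: 22 (11Z)-alkene C20-aldehyde: tert-butyl 15-(tert-butyldimethylsilyloxy)-8,8-ethylenedioxy-20-oxo-17-norlabd-11-en-19-oate, via ylide 21 (not isolated)
Conditions: 18, NaN(SiMe3)2, THF, −78 → 0 °C; ylide (1.0 equiv) added slowly to 20, THF, −78 → −20 °C
Reagents that add atoms: none
Why: Wittig olefination with one equivalent of the non-stabilised, β-branched ylide at low temperature should take the equatorial C11 aldehyde on the tertiary carbon in preference to the axial neopentyl C20 aldehyde shielded by the syn-axial tert-butyl ester; the alkene geometry is irrelevant.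

**Step 15**
Reactants: 22 alkene C20-aldehyde
Product: 23 C20 tosylhydrazone of 22
Conditions: TsNHNH2, THF, 4 Å molecular sieves, 50 °C
Reagents that add atoms: p-toluenesulfonyl hydrazide, Cc1ccc(cc1)S(=O)(=O)NN
Why: Hydrazone condensation of the non-enolisable aldehyde proceeds under neutral conditions that leave ketal, silyl ether and ester intact.

**Step 16**
Reactants: 23 C20 tosylhydrazone
Product: 25 tert-butyl (11Z)-15-(tert-butyldimethylsilyloxy)-8,8-ethylenedioxy-17-norlabd-11-en-19-oate (C20 now methyl), via N-boryl tosylhydrazine 24 (not isolated)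
Conditions: catecholborane, CHCl3, 0 °C → rt; then NaOAc·3H2O, reflux
Reagents that add atoms: none
Why: Kabalka reduction adds hydride to the C=N carbon and acetate then triggers loss of sulfinate and N2 from the diazene, converting CH=N into CH3 under conditions far milder than Wolff–Kishner reduction, so ester, ketal, silyl ether and the isolated alkene survive.

**Step 17**
Reactants: 25 C20-methyl alkene
Product: 26 tert-butyl 15-(tert-butyldimethylsilyloxy)-8,8-ethylenedioxy-17-norlabdan-19-oate
Conditions: H2 (1 atm), PtO2, EtOAc, rt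
Reagents that add atoms: none
Why: Catalytic hydrogenation of the disubstituted alkene over PtO2, chosen over Pd/C to avoid double-bond migration into the C13 stereocentre, saturates C11–C12.

**Step 18**
Reactants: 26 saturated ketal ester silyl ether
Product: 27 15-hydroxy-8-oxo-17-norlabdan-19-oic acid
Conditions: TFA/H2O (9:1), rt; then K2CO3, MeOH/H2O; acidified to pH 3
Reagents that add atoms: water, O
Why: Aqueous trifluoroacetic acid removes all three acid-labile groups at once (ketal hydrolysis, silyl ether cleavage, tert-butyl ester cleavage by alkyl–oxygen fission), the carbonate wash cleaves any trifluoroacetate formed at C15, and C9 stays in its thermodynamic equatorial configuration beside the freed ketone.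

**Step 19**
Reactants: 27 keto hydroxy acid
Product: 28 (1R,4aS,5R,8aS)-5-[(3R)-5-hydroxy-3-methylpentyl]-1,4a-dimethyl-6-methylidenedecahydronaphthalene-1-carboxylic acid
Conditions: Ph3PCH3Br (6 equiv), KOt-Bu (6 equiv), THF, reflux; then aq. NaH2PO4
Reagents that add atoms: methyltriphenylphosphonium bromide, C[P+](c1ccccc1)(c1ccccc1)c1ccccc1.[Br-]
Why: Wittig methylenation with excess ylide (carboxylate and alkoxide form first and are spectators) is the standard way from 8-oxo labdanes to 8(17)-enes, and C9 cannot be lost because its equatorial configuration is the stable one.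

**Step 20**
Reactants: 28 hydroxy acid
Product: 29 (1R,4aS,5R,8aS)-5-[(3R)-5-acetoxy-3-methylpentyl]-1,4a-dimethyl-6-methylidenedecahydronaphthalene-1-carboxylic acid (target)
Conditions: Ac2O, pyridine, DMAP (cat.), CH2Cl2, rt; aq. NaHCO3/THF, then pH 3
Reagents that add atoms: acetic anhydride, CC(=O)OC(C)=O
Why: DMAP-catalysed acetylation esterifies the primary alcohol, and any mixed anhydride at the hindered carboxyl is hydrolysed in the aqueous work-up.

**Compound list**

1 | 6-methoxy-1-tetralone | COc1ccc2C(=O)CCCc2c1 | starting material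
2 | rac-6-methoxy-1,2,3,4-tetrahydronaphthalene-1-carbonitrile | COc1ccc2C(C#N)CCCc2c1 | intermediate
3 | rac-6-methoxy-1-methyl-1,2,3,4-tetrahydronaphthalene-1-carbonitrile | COc1ccc2c(c1)CCCC2(C)C#N | intermediate
4 | rac-6-methoxy-1-methyl-1,2,3,4-tetrahydronaphthalene-1-carboxylic acid | COc1ccc2c(c1)CCCC2(C)C(=O)O | intermediate
5 | 1-phenylethylammonium (R)-6-methoxy-1-methyl-1,2,3,4-tetrahydronaphthalene-1-carboxylate (one amine enantiomer, its stereochemistry not shown here or in step 4) | COc1ccc2c(c1)CCC[C@@]2(C)C(=O)[O-].CC([NH3+])c1ccccc1 | intermediate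
6 | (R)-6-methoxy-1-methyl-1,2,3,4-tetrahydronaphthalene-1-carboxylic acid | COc1ccc2c(c1)CCC[C@@]2(C)C(=O)O | intermediate
7 | (R)-6-methoxy-1-methyl-1,2,3,4,5,8-hexahydronaphthalene-1-carboxylic acid (dihydroanisole acid) | COC1=CCC2=C(C1)CCC[C@@]2(C)C(=O)O | intermediate
8 | (R)-1-methyl-6-oxo-1,2,3,4,5,6,7,8-octahydronaphthalene-1-carboxylic acid (β,γ-unsaturated keto acid) | O=C1CCC2=C(C1)CCC[C@@]2(C)C(=O)O | intermediate
9 | (1R)-1-methyl-6-oxo-1,2,3,4,6,7,8,8a-octahydronaphthalene-1-carboxylic acid, mixture of 8a-epimers | O=C1CCC2C(=C1)CCC[C@@]2(C)C(=O)O | intermediate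
10 | tert-butyl (1R)-1-methyl-6-oxo-1,2,3,4,6,7,8,8a-octahydronaphthalene-1-carboxylate, mixture of 8a-epimers | O=C1CCC2C(=C1)CCC[C@@]2(C)C(=O)OC(C)(C)C | intermediate
11 | tert-butyl (1R,8aS)-1-methyl-6-oxo-1,2,3,4,6,7,8,8a-octahydronaphthalene-1-carboxylate | O=C1CC[C@H]2C(=C1)CCC[C@@]2(C)C(=O)OC(C)(C)C | intermediate
12 | acetylene | C#C | starting material
13 | cyclobutene photoadduct (8-oxo tert-butyl ester, cis-fused C20H=C11H bridge on C10/C9, trans to H5) | O=C1CC[C@H]2[C@@]3(C=C[C@H]13)CCC[C@@]2(C)C(=O)OC(C)(C)C | intermediate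
14 | 8,8-ethylenedioxy ketal of 13 | O1CCOC12CC[C@H]3[C@@]4(C=C[C@H]24)CCC[C@@]3(C)C(=O)OC(C)(C)C | intermediate
15 | (S)-2-methylbutane-1,4-diol | OC[C@@H](C)CCO | starting material
16 | (S)-4-(tert-butyldimethylsilyloxy)-2-methylbutan-1-ol | OC[C@@H](C)CCO[Si](C)(C)C(C)(C)C | intermediate
17 | (S)-tert-butyl(4-iodo-3-methylbutoxy)dimethylsilane | IC[C@@H](C)CCO[Si](C)(C)C(C)(C)C | intermediate
18 | [(S)-4-(tert-butyldimethylsilyloxy)-2-methylbutyl]triphenylphosphonium iodide | CC(C)(C)[Si](C)(C)OCC[C@H](C)C[P+](c1ccccc1)(c1ccccc1)c1ccccc1.[I-] | intermediate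
19 | secondary ozonide of 14 (1,2,4-trioxolane across C11 and C20) | O1CCOC12CC[C@H]3[C@@]4(C5OC(OO5)[C@H]24)CCC[C@@]3(C)C(=O)OC(C)(C)C | intermediate
20 | ketal dialdehyde (C11 formyl on C9, C20 formyl on C10, cis) | O1CCOC12CC[C@H]3[C@](C=O)([C@@H]2C=O)CCC[C@@]3(C)C(=O)OC(C)(C)C | intermediate
21 | [(S)-4-(tert-butyldimethylsilyloxy)-2-methylbutylidene]triphenylphosphorane | CC(C)(C)[Si](C)(C)OCC[C@H](C)C=P(c1ccccc1)(c1ccccc1)c1ccccc1 | intermediate
22 | tert-butyl (11Z)-15-(tert-butyldimethylsilyloxy)-8,8-ethylenedioxy-20-oxo-17-norlabd-11-en-19-oate | O1CCOC12CC[C@H]3[C@](C=O)([C@@H]2/C=C\[C@@H](C)CCO[Si](C)(C)C(C)(C)C)CCC[C@@]3(C)C(=O)OC(C)(C)C | intermediate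
23 | C20 tosylhydrazone of 22 | O1CCOC12CC[C@H]3[C@](C=NNS(=O)(=O)c4ccc(C)cc4)([C@@H]2/C=C\[C@@H](C)CCO[Si](C)(C)C(C)(C)C)CCC[C@@]3(C)C(=O)OC(C)(C)C | intermediate
24 | N-(1,3,2-benzodioxaborol-2-yl) tosylhydrazine from 23 | O1CCOC12CC[C@H]3[C@](CN(B4Oc5ccccc5O4)NS(=O)(=O)c4ccc(C)cc4)([C@@H]2/C=C\[C@@H](C)CCO[Si](C)(C)C(C)(C)C)CCC[C@@]3(C)C(=O)OC(C)(C)C | intermediate
25 | tert-butyl (11Z)-15-(tert-butyldimethylsilyloxy)-8,8-ethylenedioxy-17-norlabd-11-en-19-oate | O1CCOC12CC[C@H]3[C@](C)([C@@H]2/C=C\[C@@H](C)CCO[Si](C)(C)C(C)(C)C)CCC[C@@]3(C)C(=O)OC(C)(C)C | intermediate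
26 | tert-butyl 15-(tert-butyldimethylsilyloxy)-8,8-ethylenedioxy-17-norlabdan-19-oate | O1CCOC12CC[C@H]3[C@](C)([C@@H]2CC[C@@H](C)CCO[Si](C)(C)C(C)(C)C)CCC[C@@]3(C)C(=O)OC(C)(C)C | intermediate
27 | 15-hydroxy-8-oxo-17-norlabdan-19-oic acid | O=C1CC[C@H]2[C@](C)([C@@H]1CC[C@@H](C)CCO)CCC[C@@]2(C)C(=O)O | intermediate
28 | (1R,4aS,5R,8aS)-5-[(3R)-5-hydroxy-3-methylpentyl]-1,4a-dimethyl-6-methylidenedecahydronaphthalene-1-carboxylic acid | C=C1CC[C@H]2[C@@](C)(CCC[C@@]2(C)C(=O)O)[C@@H]1CC[C@@H](C)CCO | intermediate
29 | (1R,4aS,5R,8aS)-5-[(3R)-5-acetoxy-3-methylpentyl]-1,4a-dimethyl-6-methylidenedecahydronaphthalene-1-carboxylic acid | C=C1CC[C@H]2[C@@](C)(CCC[C@@]2(C)C(=O)O)[C@@H]1CC[C@@H](C)CCOC(C)=O | target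

**Totals and risks**

Total steps: 20. Longest linear sequence: 17 (steps 1–9 and 13–20; steps 10–12 make the side-chain salt).

Step 8. The cyclobutene product may be consumed by secondary photochemistry (acyl shift of its β,γ-unsaturated ketone), acetylene uptake may be slow, or face selectivity at C10 may be eroded by the syn-axial ester. Fallback: setting out from 11, irradiation (λ > 340 nm, CH2Cl2) with vinylene carbonate should give the keto carbonate photoadduct F1 with the same C10–C20 and C9–C11 bonds and no light-sensitive chromophore; Et3N converges it on the cis ring fusion if needed. Ketalisation as in step 9 gives the ketal carbonate F2, K2CO3/MeOH gives the cis-diol F3, and NaIO4 (THF/H2O) cleaves the glycol to dialdehyde 20, where the route is rejoined.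

Step 14. The ylide may not discriminate enough between the two aldehydes, giving olefination at C20 or bis-olefination, or it may be lost to enolisation of the C11 aldehyde. Fallback: setting out from 14, ozonolysis with NaBH4 work-up gives the 11,20-diol F4. TEMPO/PhI(OAc)2 oxidises the less hindered C11 carbinol and carries the resulting lactol on to the γ-lactone F5 (carbonyl at C11, oxygen on C20). i-Bu2AlH at −78 °C gives the lactol F6, ylide 21 (2.2 equiv) olefinates only the masked C11 aldehyde to give the alkenyl C20 alcohol F7, and Dess–Martin oxidation returns aldehyde 22.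

Step 7. Equilibration at C8a is not expected to favour one epimer strongly, so throughput depends on separation and recycling, and the epimers may be hard to separate. Fallback: setting out from 9, TsOH in refluxing toluene lets the epimers interconvert while the carboxyl adds reversibly to C10. The keto lactone F8, whose ring B sits equatorially only when H5 is anti to the lactone bridge, should accumulate and is separated from unlactonised acid by bicarbonate extraction. Et3N (CH2Cl2, 0 °C) then opens it by β-elimination to the single-epimer enone acid F9, and tert-butyl 2,2,2-trichloroacetimidate with BF3·OEt2 (cat.) gives 11.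

**Further compounds**

F1 | step 8 | keto carbonate photoadduct (cyclobutane-fused cyclic carbonate on C10/C9) | O=C1CC[C@H]2[C@@]3(C4OC(=O)OC4[C@H]13)CCC[C@@]2(C)C(=O)OC(C)(C)C
F2 | step 8 | 8,8-ethylenedioxy ketal of F1 | O1CCOC12CC[C@H]3[C@@]4(C5OC(=O)OC5[C@H]24)CCC[C@@]3(C)C(=O)OC(C)(C)C
F3 | step 8 | ketal cyclobutane-11,20-diol | O1CCOC12CC[C@H]3[C@@]4(C(O)C(O)[C@H]24)CCC[C@@]3(C)C(=O)OC(C)(C)C
F4 | step 14 | ketal 11,20-diol | O1CCOC12CC[C@H]3[C@](CO)([C@@H]2CO)CCC[C@@]3(C)C(=O)OC(C)(C)C
F5 | step 14 | ketal 11,20-olide (γ-lactone, carbonyl at C11) | O1CCOC12CC[C@H]3[C@@]4(COC(=O)[C@H]24)CCC[C@@]3(C)C(=O)OC(C)(C)C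
F6 | step 14 | ketal 11,20-lactol | O1CCOC12CC[C@H]3[C@@]4(COC(O)[C@H]24)CCC[C@@]3(C)C(=O)OC(C)(C)C
F7 | step 14 | (11Z)-alkenyl C20 alcohol | O1CCOC12CC[C@H]3[C@](CO)([C@@H]2/C=C\[C@@H](C)CCO[Si](C)(C)C(C)(C)C)CCC[C@@]3(C)C(=O)OC(C)(C)C
F8 | step 7 | keto lactone (C19 carboxyl added to C10, H5 anti to the bridge) | O=C1CC[C@H]2[C@]3(C1)CCC[C@@]2(C)C(=O)O3
F9 | step 7 | (1R,8aS)-1-methyl-6-oxo-1,2,3,4,6,7,8,8a-octahydronaphthalene-1-carboxylic acid | O=C1CC[C@H]2C(=C1)CCC[C@@]2(C)C(=O)O
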